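## Retrosynthetic overview

1. The only ring, the 36-membered lactone, is closed second to last by an intramolecular Horner–Wadsworth–Emmons (HWE) olefination at C2=C3 between a C35 phosphonopropionate ester and a C3 tetraenal; global desilylation follows.
2. The pentaene comes from a Suzuki coupling (C9–C10) of an (E)-alkenyl-Bpin with 7-bromohepta-2,4,6-trienal; the alkenyl-Bpin comes from chiral phosphoric acid (CPA) allylboration of a C13 aldehyde (sets C13) and cross-metathesis with vinyl-Bpin.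
3. The C13 aldehyde and the C21 ketone are unveiled together by one ozonolysis of a terminal vinyl group and a 1,1-disubstituted alkene.
4. The C19–C23 unit is built on the bis(boronate) CH2=C(CH2Bpin)2 by two sequential CPA-catalysed allylborations with enantiomeric catalysts (new), joining a West aldehyde (C13–C19) to an East aldehyde (C23–C35) and setting C19 and C23.
5. West aldehyde: two iterative CPA allylborations from 3,3-dimethoxypropanal (C17 is the first stereocentre, then C15). East aldehyde: CPA allylboration of isobutyraldehyde (C35), a boron aldol (C25), cross-metathesis and hydrogenation.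

Assumptions and notation: the target is the open-chain hydroxy-ketone form drawn; C1–C35 is the macrolide numbering (C1 lactone carbonyl, C35 the isopropyl carbinol); TES = triethylsilyl, pin = pinacolato, TRIP = 3,3'-bis(2,4,6-triisopropylphenyl)-1,1'-binaphthyl-2,2'-diyl hydrogen phosphate, with (R)-TRIP taken to deliver the allyl group to the aldehyde Re face and (S)-TRIP to the Si face; (−)-Ipc2BCl is taken to direct a methyl-ketone enolate to the aldehyde Re face; compound 13 and everything made from it is a 1:1 mixture of epimers at the phosphonate-bearing carbon, which becomes C2 in step 24.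

## Route

Step 1
Reactants: 1 3,3-dimethoxypropanal; 2 allylboronic acid pinacol ester
Product: 3 (3S)-1,1-dimethoxyhex-5-en-3-ol
Conditions: (S)-TRIP (5 mol%), 4 Å MS, toluene, −30 °C; aq. NaHCO3
Reagents that add atoms: none
Why: CPA-catalysed allylboration through a chair transition state (acid bound to a boronate oxygen and the formyl H) adds allyl to the Si face and sets C17 as the first stereocentre from achiral materials.

Step 2
Reactants: 3 (3S)-1,1-dimethoxyhex-5-en-3-ol
Product: 4 triethyl{[(3S)-1,1-dimethoxyhex-5-en-3-yl]oxy}silane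
Conditions: TESCl, imidazole, DMF, 0 → 23 °C
Reagents that add atoms: chlorotriethylsilane, CC[Si](Cl)(CC)CC
Why: Standard silyl ether formation under basic conditions that leave the dimethyl acetal untouched.

Step 3
Reactants: 4 triethyl{[(3S)-1,1-dimethoxyhex-5-en-3-yl]oxy}silane
Product: 5 (3S)-5,5-dimethoxy-3-(triethylsilyloxy)pentanal
Conditions: O3, CH2Cl2, −78 °C; then PPh3, −78 → 23 °C
Reagents that add atoms: ozone, [O-][O+]=O
Why: Ozonolysis with reductive work-up converts the terminal alkene into the C15 aldehyde without touching the silyl ether or acetal.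

Step 4
Reactants: 5 (3S)-5,5-dimethoxy-3-(triethylsilyloxy)pentanal; 2 allylboronic acid pinacol ester
Product: 6 (4S,6S)-8,8-dimethoxy-6-(triethylsilyloxy)oct-1-en-4-ol
Conditions: (S)-TRIP (5 mol%), 4 Å MS, toluene, −30 °C
Reagents that add atoms: none
Why: A second CPA-catalysed allylboration, Si-face attack under catalyst control on the β-silyloxy aldehyde, sets C15 syn to C17.

Step 5
Reactants: 6 (4S,6S)-8,8-dimethoxy-6-(triethylsilyloxy)oct-1-en-4-ol
Product: 8 (3S,5S)-3,5-bis(triethylsilyloxy)oct-7-enal, via bis-TES dimethyl acetal 7 (not isolated)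
Conditions: TESOTf (3 equiv), 2,4,6-collidine (4 equiv), CH2Cl2, 0 °C; then H2O
Reagents that add atoms: triethylsilyl trifluoromethanesulfonate, CC[Si](CC)(CC)OS(=O)(=O)C(F)(F)F; water, O
Why: Silylation of the alcohol is followed in the same flask by Fujioka-type acetal cleavage (silyl triflate activation, collidinium adduct, hydrolysis), a non-acidic unmasking that spares the TES ethers and the β-silyloxy aldehyde.

Step 6
Reactants: 9 2-methylpropanal; 2 allylboronic acid pinacol ester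
Product: 10 (3R)-2-methylhex-5-en-3-ol
Conditions: (R)-TRIP (5 mol%), 4 Å MS, toluene, −30 °C
Reagents that add atoms: none
Why: CPA-catalysed allylboration of an α-branched aldehyde with Re-face attack sets C35 (R).

Step 7
Reactants: 10 (3R)-2-methylhex-5-en-3-ol; 11 2-(diethoxyphosphoryl)acetic acid
Product: 12 (3R)-2-methylhex-5-en-3-yl 2-(diethoxyphosphoryl)acetate
Conditions: DCC, DMAP (cat.), CH2Cl2, 0 → 23 °C
Reagents that add atoms: none
Why: Steglich esterification installs the future C1–C2 unit on the C35 oxygen, where it also serves as the protecting group.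

Step 8
Reactants: 12 (3R)-2-methylhex-5-en-3-yl 2-(diethoxyphosphoryl)acetate
Product: 13 (3R)-2-methylhex-5-en-3-yl 2-(diethoxyphosphoryl)propanoate
Conditions: NaH (1.0 equiv), THF, 0 °C; MeI (1.05 equiv), 0 → 23 °C
Reagents that add atoms: iodomethane, CI
Why: C-alkylation of the stabilised phosphonoacetate anion introduces the C2 methyl group; the new centre is unselective and is destroyed in the HWE step.

Step 9
Reactants: 14 oct-7-en-2-one; 1 3,3-dimethoxypropanal
Product: 15 (9S)-9-hydroxy-11,11-dimethoxyundec-1-en-7-one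
Conditions: (−)-Ipc2BCl, Et3N, Et2O, −78 °C; then 1, −78 → −20 °C; MeOH, pH 7 buffer, 30% H2O2, 0 °C
Reagents that add atoms: none
Why: Paterson boron aldol reaction, with kinetic enolisation on the methyl side and reagent-controlled Re-face addition, sets C25 (S); about 80–90% ee is expected and the minor epimer is removed as a separable diastereomer after step 16.

Step 10
Reactants: 15 (9S)-9-hydroxy-11,11-dimethoxyundec-1-en-7-one; 13 (3R)-2-methylhex-5-en-3-yl 2-(diethoxyphosphoryl)propanoate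
Product: 16 (3R,13S)-13-hydroxy-15,15-dimethoxy-2-methyl-11-oxopentadec-5-en-3-yl 2-(diethoxyphosphoryl)propanoate (E/Z mixture)
Conditions: second-generation Hoveyda–Grubbs catalyst RuCl2(H2IMes)(=CH-C6H4-2-OiPr) (5 mol%), 13 (2 equiv), CH2Cl2, 40 °C
Reagents that add atoms: none
Why: Olefin cross-metathesis of two unhindered terminal alkenes joins C32 to C33; alkene geometry is irrelevant.

Step 11
Reactants: 16 (3R,13S)-13-hydroxy-15,15-dimethoxy-2-methyl-11-oxopentadec-5-en-3-yl 2-(diethoxyphosphoryl)propanoate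
Product: 17 (3R,13S)-13-hydroxy-15,15-dimethoxy-2-methyl-11-oxopentadecan-3-yl 2-(diethoxyphosphoryl)propanoate
Conditions: H2 (1 atm), Pd/C (10 wt% Pd on carbon), EtOAc, 23 °C
Reagents that add atoms: none
Why: Catalytic hydrogenation saturates the only alkene; ketone, acetal, ester and phosphonate are inert.

Step 12
Reactants: 17 (3R,13S)-13-hydroxy-15,15-dimethoxy-2-methyl-11-oxopentadecan-3-yl 2-(diethoxyphosphoryl)propanoate
Product: 19 (3R,13S)-2-methyl-11,15-dioxo-13-(triethylsilyloxy)pentadecan-3-yl 2-(diethoxyphosphoryl)propanoate, via TES-protected dimethyl acetal 18 (not isolated)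
Conditions: TESOTf (3 equiv), 2,4,6-collidine (4 equiv), CH2Cl2, 0 °C; then H2O
Reagents that add atoms: triethylsilyl trifluoromethanesulfonate, CC[Si](CC)(CC)OS(=O)(=O)C(F)(F)F; water, O
Why: The same silylation and Fujioka acetal cleavage as in step 5 gives the East aldehyde (C23–C35) without acid, so the β-silyloxy ketone and aldehyde do not eliminate.

Step 13
Reactants: 20 3-chloro-2-(chloromethyl)prop-1-ene; 21 bis(pinacolato)diboron
Product: 22 2,2'-(2-methylidenepropane-1,3-diyl)bis(4,4,5,5-tetramethyl-1,3,2-dioxaborolane)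
Conditions: Pd2(dba)3 (2.5 mol%), 21 (2.2 equiv), THF, 60 °C
Reagents that add atoms: none
Why: Borylation of allylic chlorides with zerovalent palladium (π-allyl formation, B–B transmetalation, reductive elimination) at both termini gives the bis(boronate) linchpin.

Step 14
Reactants: 8 (3S,5S)-3,5-bis(triethylsilyloxy)oct-7-enal; 22 2,2'-(2-methylidenepropane-1,3-diyl)bis(4,4,5,5-tetramethyl-1,3,2-dioxaborolane)
Product: 23 (4S,6R,8S)-2-[(4,4,5,5-tetramethyl-1,3,2-dioxaborolan-2-yl)methyl]-6,8-bis(triethylsilyloxy)undeca-1,10-dien-4-ol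
Conditions: (S)-TRIP (10 mol%), 22 (3 equiv), 4 Å MS, toluene, −30 °C; excess 22 recovered
Reagents that add atoms: none
Why: Proposed new method: CPA-catalysed enantioselective mono-allylboration with a 2-(borylmethyl)allylboronate, in which the acid binds a pinacol oxygen and the formyl H in the usual chair transition state so that (S)-TRIP delivers C20 to the Si face of 8 (C19 set anti to C17 under catalyst control) and the product, now a bulkier 2-substituted allylboronate, reacts more slowly so that excess 22 stops the reaction at the mono-adduct; the closest known reaction types are CPA-catalysed allyl- and methallylboration of aldehydes with simple pinacol boronates and the stoichiometric diisopinocampheylborane double allylboration of the same four-carbon unit.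

Step 15
Reactants: 23 (4S,6R,8S)-2-[(4,4,5,5-tetramethyl-1,3,2-dioxaborolan-2-yl)methyl]-6,8-bis(triethylsilyloxy)undeca-1,10-dien-4-ol
Product: 24 2-[(4S,6S,8S)-2-methylidene-4,6,8-tris(triethylsilyloxy)undec-10-en-1-yl]-4,4,5,5-tetramethyl-1,3,2-dioxaborolane
Conditions: TESOTf, 2,6-lutidine, CH2Cl2, −78 °C
Reagents that add atoms: triethylsilyl trifluoromethanesulfonate, CC[Si](CC)(CC)OS(=O)(=O)C(F)(F)F
Why: Silylation of the C19 hydroxyl prevents intramolecular O–B chelation or ester exchange that would disturb the next catalyst-controlled allylboration.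

Step 16
Reactants: 24 2-[(4S,6S,8S)-2-methylidene-4,6,8-tris(triethylsilyloxy)undec-10-en-1-yl]-4,4,5,5-tetramethyl-1,3,2-dioxaborolane; 19 (3R,13S)-2-methyl-11,15-dioxo-13-(triethylsilyloxy)pentadecan-3-yl 2-(diethoxyphosphoryl)propanoate
Product: 25 (3R,13S,15R,19S,21S,23S)-15-hydroxy-2-methyl-17-methylidene-11-oxo-13,19,21,23-tetrakis(triethylsilyloxy)hexacos-25-en-3-yl 2-(diethoxyphosphoryl)propanoate
Conditions: (R)-TRIP (10–20 mol%), 24 (1.2 equiv), 4 Å MS, toluene, −30 → 0 °C
Reagents that add atoms: none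
Why: Proposed new method: fragment-coupling CPA-catalysed allylboration with a fully functionalised 2-substituted allyl-Bpin, where the enantiomeric catalyst (R)-TRIP enforces Re-face attack on aldehyde 19 through the same chair transition state, forging C22–C23 and setting C23 anti to C25 (pseudo-meso to C19) with the aldehyde reacting in preference to the C27 ketone; the closest known reaction type is CPA-catalysed allyl- and methallylboration with simple reagents, where β-silyloxy aldehydes are known to follow catalyst control.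

Step 17
Reactants: 25 (3R,13S,15R,19S,21S,23S)-15-hydroxy-2-methyl-17-methylidene-11-oxo-13,19,21,23-tetrakis(triethylsilyloxy)hexacos-25-en-3-yl 2-(diethoxyphosphoryl)propanoate
Product: 26 (3R,13S,15R,19S,21S,23S)-2-methyl-17-methylidene-11-oxo-13,15,19,21,23-pentakis(triethylsilyloxy)hexacos-25-en-3-yl 2-(diethoxyphosphoryl)propanoate
Conditions: TESOTf, 2,6-lutidine, CH2Cl2, −78 °C
Reagents that add atoms: triethylsilyl trifluoromethanesulfonate, CC[Si](CC)(CC)OS(=O)(=O)C(F)(F)F
Why: Silylation of C23-OH protects the future β-hydroxy ketone against retro-aldol and elimination in the basic late steps.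

Step 18
Reactants: 26 (3R,13S,15R,19S,21S,23S)-2-methyl-17-methylidene-11-oxo-13,15,19,21,23-pentakis(triethylsilyloxy)hexacos-25-en-3-yl 2-(diethoxyphosphoryl)propanoate
Product: 27 (3R,13S,15S,19R,21S,23R)-2-methyl-11,17,25-trioxo-13,15,19,21,23-pentakis(triethylsilyloxy)pentacosan-3-yl 2-(diethoxyphosphoryl)propanoate
Conditions: O3, CH2Cl2, −78 °C; then PPh3, −78 → 23 °C
Reagents that add atoms: ozone, [O-][O+]=O
Why: One ozonolysis cleaves both alkenes, unveiling the C21 ketone and the C13 aldehyde while silyl ethers, the C27 ketone and the phosphonate stay intact.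

Step 19
Reactants: 27 (3R,13S,15S,19R,21S,23R)-2-methyl-11,17,25-trioxo-13,15,19,21,23-pentakis(triethylsilyloxy)pentacosan-3-yl 2-(diethoxyphosphoryl)propanoate; 2 allylboronic acid pinacol ester
Product: 28 (3R,13S,15S,19R,21S,23S,25S)-25-hydroxy-2-methyl-11,17-dioxo-13,15,19,21,23-pentakis(triethylsilyloxy)octacos-27-en-3-yl 2-(diethoxyphosphoryl)propanoate
Conditions: (S)-TRIP (10 mol%), 4 Å MS, toluene, −30 °C
Reagents that add atoms: none
Why: CPA-catalysed allylboration is aldehyde-selective over the two ketones and Si-face attack under catalyst control sets C13 (S), syn to C15.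

Step 20
Reactants: 28 (3R,13S,15S,19R,21S,23S,25S)-25-hydroxy-2-methyl-11,17-dioxo-13,15,19,21,23-pentakis(triethylsilyloxy)octacos-27-en-3-yl 2-(diethoxyphosphoryl)propanoate; 29 vinylboronic acid pinacol ester
Product: 30 (3R,13S,15S,19R,21S,23S,25S,27E)-25-hydroxy-2-methyl-11,17-dioxo-28-(4,4,5,5-tetramethyl-1,3,2-dioxaborolan-2-yl)-13,15,19,21,23-pentakis(triethylsilyloxy)octacos-27-en-3-yl 2-(diethoxyphosphoryl)propanoate
Conditions: second-generation Hoveyda–Grubbs catalyst RuCl2(H2IMes)(=CH-C6H4-2-OiPr) (10 mol%), 29 (5 equiv), CH2Cl2, 40 °C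
Reagents that add atoms: none
Why: Cross-metathesis of a terminal alkene with vinyl-Bpin gives the E-alkenylboronate (C10=C11) selectively.

Step 21
Reactants: 31 glutaconaldehyde potassium salt
Product: 32 (2E,4E)-5-bromopenta-2,4-dienal
Conditions: PPh3, Br2, CH2Cl2, 0 → 23 °C
Reagents that add atoms: bromine, BrBr
Why: The enolate oxygen is activated as an oxyphosphonium ion and displaced by bromide in a vinylogous addition–elimination, giving the all-E bromodienal.

Step 22
Reactants: 32 (2E,4E)-5-bromopenta-2,4-dienal; 33 (triphenylphosphoranylidene)acetaldehyde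
Product: 34 (2E,4E,6E)-7-bromohepta-2,4,6-trienal
Conditions: 33 (1.0 equiv), toluene, 60 °C; then cat. iodine, hexane, 23 °C
Reagents that add atoms: none
Why: Wittig two-carbon homologation with a stabilised ylide is E-selective, and limiting the ylide keeps over-homologation low.

Step 23
Reactants: 30 (3R,13S,15S,19R,21S,23S,25S,27E)-25-hydroxy-2-methyl-11,17-dioxo-28-(4,4,5,5-tetramethyl-1,3,2-dioxaborolan-2-yl)-13,15,19,21,23-pentakis(triethylsilyloxy)octacos-27-en-3-yl 2-(diethoxyphosphoryl)propanoate; 34 (2E,4E,6E)-7-bromohepta-2,4,6-trienal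
Product: 35 (3R,13S,15S,19R,21S,23S,25S,27E,29E,31E,33E)-25-hydroxy-2-methyl-11,17,35-trioxo-13,15,19,21,23-pentakis(triethylsilyloxy)pentatriaconta-27,29,31,33-tetraen-3-yl 2-(diethoxyphosphoryl)propanoate
Conditions: Pd(PPh3)4 (10 mol%), Tl2CO3, THF/H2O 3:1, 23 °C, dark
Reagents that add atoms: none
Why: Suzuki–Miyaura coupling forms C9–C10 with retention of both alkene geometries, and the weak carbonate base at room temperature avoids premature olefination between aldehyde and phosphonate.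

Step 24
Reactants: 35 (3R,13S,15S,19R,21S,23S,25S,27E,29E,31E,33E)-25-hydroxy-2-methyl-11,17,35-trioxo-13,15,19,21,23-pentakis(triethylsilyloxy)pentatriaconta-27,29,31,33-tetraen-3-yl 2-(diethoxyphosphoryl)propanoate
Product: 36 (3E,5E,7E,9E,11E,14S,16S,18S,20R,24S,26S,36R)-14-hydroxy-3-methyl-36-(propan-2-yl)-16,18,20,24,26-pentakis(triethylsilyloxy)-1-oxacyclohexatriaconta-3,5,7,9,11-pentaene-2,22,28-trione
Conditions: K2CO3, 18-crown-6, toluene (0.001 M), 23 → 50 °C, dark
Reagents that add atoms: none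
Why: Intramolecular Horner–Wadsworth–Emmons olefination at high dilution closes the 36-membered lactone, the α-methyl phosphonate giving the E trisubstituted C2=C3 enoate.

Step 25
Reactants: 36 (3E,5E,7E,9E,11E,14S,16S,18S,20R,24S,26S,36R)-14-hydroxy-3-methyl-36-(propan-2-yl)-16,18,20,24,26-pentakis(triethylsilyloxy)-1-oxacyclohexatriaconta-3,5,7,9,11-pentaene-2,22,28-trione
Product: 37 (3E,5E,7E,9E,11E,14S,16S,18S,20R,24S,26S,36R)-14,16,18,20,24,26-hexahydroxy-3-methyl-36-(propan-2-yl)-1-oxacyclohexatriaconta-3,5,7,9,11-pentaene-2,22,28-trione (CNP0167014.1)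
Conditions: HF·pyridine, pyridine, THF, 0 → 23 °C, dark
Reagents that add atoms: none
Why: Buffered fluoride cleaves the five TES ethers under conditions tolerated by the pentaene and the β-hydroxy ketones, giving the target.

## Compound list

1 | 3,3-dimethoxypropanal | COC(CC=O)OC | starting material
2 | allylboronic acid pinacol ester | C=CCB1OC(C)(C)C(C)(C)O1 | starting material
3 | (3S)-1,1-dimethoxyhex-5-en-3-ol | C=CC[C@H](O)CC(OC)OC | intermediate
4 | triethyl{[(3S)-1,1-dimethoxyhex-5-en-3-yl]oxy}silane | C=CC[C@H](O[Si](CC)(CC)CC)CC(OC)OC | intermediate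
5 | (3S)-5,5-dimethoxy-3-(triethylsilyloxy)pentanal | O=CC[C@H](O[Si](CC)(CC)CC)CC(OC)OC | intermediate
6 | (4S,6S)-8,8-dimethoxy-6-(triethylsilyloxy)oct-1-en-4-ol | C=CC[C@H](O)C[C@H](O[Si](CC)(CC)CC)CC(OC)OC | intermediate
7 | (4S,6S)-8,8-dimethoxy-4,6-bis(triethylsilyloxy)oct-1-ene | C=CC[C@H](O[Si](CC)(CC)CC)C[C@H](O[Si](CC)(CC)CC)CC(OC)OC | intermediate
8 | (3S,5S)-3,5-bis(triethylsilyloxy)oct-7-enal | C=CC[C@H](O[Si](CC)(CC)CC)C[C@H](O[Si](CC)(CC)CC)CC=O | intermediate
9 | 2-methylpropanal | CC(C)C=O | starting material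
10 | (3R)-2-methylhex-5-en-3-ol | C=CC[C@H](C(C)C)O | intermediate
11 | 2-(diethoxyphosphoryl)acetic acid | CCOP(=O)(CC(=O)O)OCC | starting material
12 | (3R)-2-methylhex-5-en-3-yl 2-(diethoxyphosphoryl)acetate | C=CC[C@H](C(C)C)OC(=O)CP(=O)(OCC)OCC | intermediate
13 | (3R)-2-methylhex-5-en-3-yl 2-(diethoxyphosphoryl)propanoate | C=CC[C@H](C(C)C)OC(=O)C(C)P(=O)(OCC)OCC | intermediate
14 | oct-7-en-2-one | CC(=O)CCCCC=C | starting material
15 | (9S)-9-hydroxy-11,11-dimethoxyundec-1-en-7-one | COC(OC)C[C@H](O)CC(=O)CCCCC=C | intermediate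
16 | (3R,13S)-13-hydroxy-15,15-dimethoxy-2-methyl-11-oxopentadec-5-en-3-yl 2-(diethoxyphosphoryl)propanoate | COC(OC)C[C@H](O)CC(=O)CCCCC=CC[C@H](C(C)C)OC(=O)C(C)P(=O)(OCC)OCC | intermediate
17 | (3R,13S)-13-hydroxy-15,15-dimethoxy-2-methyl-11-oxopentadecan-3-yl 2-(diethoxyphosphoryl)propanoate | COC(OC)C[C@H](O)CC(=O)CCCCCCC[C@H](C(C)C)OC(=O)C(C)P(=O)(OCC)OCC | intermediate
18 | (3R,13S)-15,15-dimethoxy-2-methyl-11-oxo-13-(triethylsilyloxy)pentadecan-3-yl 2-(diethoxyphosphoryl)propanoate | COC(OC)C[C@H](O[Si](CC)(CC)CC)CC(=O)CCCCCCC[C@H](C(C)C)OC(=O)C(C)P(=O)(OCC)OCC | intermediate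
19 | (3R,13S)-2-methyl-11,15-dioxo-13-(triethylsilyloxy)pentadecan-3-yl 2-(diethoxyphosphoryl)propanoate | O=CC[C@H](O[Si](CC)(CC)CC)CC(=O)CCCCCCC[C@H](C(C)C)OC(=O)C(C)P(=O)(OCC)OCC | intermediate
20 | 3-chloro-2-(chloromethyl)prop-1-ene | C=C(CCl)CCl | starting material
21 | bis(pinacolato)diboron | CC1(C)OB(OC1(C)C)B1OC(C)(C)C(C)(C)O1 | starting material
22 | 2,2'-(2-methylidenepropane-1,3-diyl)bis(4,4,5,5-tetramethyl-1,3,2-dioxaborolane) | C=C(CB1OC(C)(C)C(C)(C)O1)CB1OC(C)(C)C(C)(C)O1 | intermediate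
23 | (4S,6R,8S)-2-[(4,4,5,5-tetramethyl-1,3,2-dioxaborolan-2-yl)methyl]-6,8-bis(triethylsilyloxy)undeca-1,10-dien-4-ol | C=CC[C@H](O[Si](CC)(CC)CC)C[C@H](O[Si](CC)(CC)CC)C[C@@H](O)CC(=C)CB1OC(C)(C)C(C)(C)O1 | intermediate
24 | 2-[(4S,6S,8S)-2-methylidene-4,6,8-tris(triethylsilyloxy)undec-10-en-1-yl]-4,4,5,5-tetramethyl-1,3,2-dioxaborolane | C=CC[C@H](O[Si](CC)(CC)CC)C[C@H](O[Si](CC)(CC)CC)C[C@@H](O[Si](CC)(CC)CC)CC(=C)CB1OC(C)(C)C(C)(C)O1 | intermediate
25 | (3R,13S,15R,19S,21S,23S)-15-hydroxy-2-methyl-17-methylidene-11-oxo-13,19,21,23-tetrakis(triethylsilyloxy)hexacos-25-en-3-yl 2-(diethoxyphosphoryl)propanoate | C=CC[C@H](O[Si](CC)(CC)CC)C[C@H](O[Si](CC)(CC)CC)C[C@@H](O[Si](CC)(CC)CC)CC(=C)C[C@@H](O)C[C@H](O[Si](CC)(CC)CC)CC(=O)CCCCCCC[C@H](C(C)C)OC(=O)C(C)P(=O)(OCC)OCC | intermediate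
26 | (3R,13S,15R,19S,21S,23S)-2-methyl-17-methylidene-11-oxo-13,15,19,21,23-pentakis(triethylsilyloxy)hexacos-25-en-3-yl 2-(diethoxyphosphoryl)propanoate | C=CC[C@H](O[Si](CC)(CC)CC)C[C@H](O[Si](CC)(CC)CC)C[C@@H](O[Si](CC)(CC)CC)CC(=C)C[C@@H](O[Si](CC)(CC)CC)C[C@H](O[Si](CC)(CC)CC)CC(=O)CCCCCCC[C@H](C(C)C)OC(=O)C(C)P(=O)(OCC)OCC | intermediate
27 | (3R,13S,15S,19R,21S,23R)-2-methyl-11,17,25-trioxo-13,15,19,21,23-pentakis(triethylsilyloxy)pentacosan-3-yl 2-(diethoxyphosphoryl)propanoate | O=CC[C@H](O[Si](CC)(CC)CC)C[C@H](O[Si](CC)(CC)CC)C[C@@H](O[Si](CC)(CC)CC)CC(=O)C[C@@H](O[Si](CC)(CC)CC)C[C@H](O[Si](CC)(CC)CC)CC(=O)CCCCCCC[C@H](C(C)C)OC(=O)C(C)P(=O)(OCC)OCC | intermediate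
28 | (3R,13S,15S,19R,21S,23S,25S)-25-hydroxy-2-methyl-11,17-dioxo-13,15,19,21,23-pentakis(triethylsilyloxy)octacos-27-en-3-yl 2-(diethoxyphosphoryl)propanoate | C=CC[C@H](O)C[C@H](O[Si](CC)(CC)CC)C[C@H](O[Si](CC)(CC)CC)C[C@@H](O[Si](CC)(CC)CC)CC(=O)C[C@@H](O[Si](CC)(CC)CC)C[C@H](O[Si](CC)(CC)CC)CC(=O)CCCCCCC[C@H](C(C)C)OC(=O)C(C)P(=O)(OCC)OCC | intermediate
29 | vinylboronic acid pinacol ester | C=CB1OC(C)(C)C(C)(C)O1 | starting material
30 | (3R,13S,15S,19R,21S,23S,25S,27E)-25-hydroxy-2-methyl-11,17-dioxo-28-(4,4,5,5-tetramethyl-1,3,2-dioxaborolan-2-yl)-13,15,19,21,23-pentakis(triethylsilyloxy)octacos-27-en-3-yl 2-(diethoxyphosphoryl)propanoate | CC1(C)OB(/C=C/C[C@H](O)C[C@H](O[Si](CC)(CC)CC)C[C@H](O[Si](CC)(CC)CC)C[C@@H](O[Si](CC)(CC)CC)CC(=O)C[C@@H](O[Si](CC)(CC)CC)C[C@H](O[Si](CC)(CC)CC)CC(=O)CCCCCCC[C@H](C(C)C)OC(=O)C(C)P(=O)(OCC)OCC)OC1(C)C | intermediate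
31 | glutaconaldehyde potassium salt | [K+].[O-]/C=C/C=C/C=O | starting material
32 | (2E,4E)-5-bromopenta-2,4-dienal | O=C/C=C/C=C/Br | intermediate
33 | (triphenylphosphoranylidene)acetaldehyde | O=CC=P(c1ccccc1)(c1ccccc1)c1ccccc1 | starting material
34 | (2E,4E,6E)-7-bromohepta-2,4,6-trienal | O=C/C=C/C=C/C=C/Br | intermediate
35 | (3R,13S,15S,19R,21S,23S,25S,27E,29E,31E,33E)-25-hydroxy-2-methyl-11,17,35-trioxo-13,15,19,21,23-pentakis(triethylsilyloxy)pentatriaconta-27,29,31,33-tetraen-3-yl 2-(diethoxyphosphoryl)propanoate | O=C/C=C/C=C/C=C/C=C/C[C@H](O)C[C@H](O[Si](CC)(CC)CC)C[C@H](O[Si](CC)(CC)CC)C[C@@H](O[Si](CC)(CC)CC)CC(=O)C[C@@H](O[Si](CC)(CC)CC)C[C@H](O[Si](CC)(CC)CC)CC(=O)CCCCCCC[C@H](C(C)C)OC(=O)C(C)P(=O)(OCC)OCC | intermediate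
36 | (3E,5E,7E,9E,11E,14S,16S,18S,20R,24S,26S,36R)-14-hydroxy-3-methyl-36-(propan-2-yl)-16,18,20,24,26-pentakis(triethylsilyloxy)-1-oxacyclohexatriaconta-3,5,7,9,11-pentaene-2,22,28-trione | C\C1=C/C=C/C=C/C=C/C=C/C[C@H](O)C[C@H](O[Si](CC)(CC)CC)C[C@H](O[Si](CC)(CC)CC)C[C@@H](O[Si](CC)(CC)CC)CC(=O)C[C@@H](O[Si](CC)(CC)CC)C[C@H](O[Si](CC)(CC)CC)CC(=O)CCCCCCC[C@H](C(C)C)OC1=O | intermediate
37 | (3E,5E,7E,9E,11E,14S,16S,18S,20R,24S,26S,36R)-14,16,18,20,24,26-hexahydroxy-3-methyl-36-(propan-2-yl)-1-oxacyclohexatriaconta-3,5,7,9,11-pentaene-2,22,28-trione | C\C1=C/C=C/C=C/C=C/C=C/C[C@H](O)C[C@H](O)C[C@H](O)C[C@@H](O)CC(=O)C[C@@H](O)C[C@H](O)CC(=O)CCCCCCC[C@H](C(C)C)OC1=O | target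

## Step count and risks

Total steps: 25. Longest linear sequence: 15 steps (steps 1–5, 14–20 and 23–25, from 1 to 37).

Steps most likely to fail:

- **Step 14 (new mono-allylboration with the bis(boronate)).** Risk: double addition or eroded catalyst control caused by the 2-(borylmethyl) substituent. The fallback uses known chemistry and sets out from 8. A Hosomi–Sakurai reaction with commercial [2-(chloromethyl)allyl]trimethylsilane and BF3·OEt2 in CH2Cl2 at −78 °C (open transition state, 1,3-anti induction from the β-silyloxy group, which is the C19 configuration needed) gives the 2-(chloromethyl) homoallylic alcohol F1. TESOTf and 2,6-lutidine give its TES ether F2. Borylation of the allylic chloride of F2 with 21 and Pd2(dba)3, as in step 13, gives 24, where the route is rejoined.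

- **Step 16 (new fragment-coupling allylboration).** Risk: the hindered, functionalised allylboronate may react sluggishly, or the phosphonate may bind the acid catalyst and lower selectivity. The fallback uses known boron aldol chemistry, sets out from 8 and avoids the boron linchpin. Acetone is enolised with (+)-Ipc2BCl and Et3N and added to 8 (Si face) to give the β-hydroxy methyl ketone F3, and TESOTf with 2,6-lutidine gives the silylated methyl ketone F4. Enolisation of F4 with (−)-Ipc2BCl and Et3N and addition to 19 (Re face) gives the β-hydroxy ketone F5, in which C21 is already a ketone. Silylation gives the pentakis-TES ketone F6, and ozonolysis (O3, then PPh3) of its single alkene gives 27, where the route is rejoined.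

- **Step 24 (macrocyclic HWE).** Risk: oligomerisation, or base-induced β-elimination at the silyloxy ketones during a slow ring closure. The fallback changes the ring-closing bond and sets out from 30. Intermolecular HWE of the phosphonate of 30 with 34 (LiCl, DBU, MeCN, 23 °C) gives the bromotetraenoate alkenylboronate F7. Intramolecular Suzuki–Miyaura macrocyclisation of F7 (Pd(PPh3)4, Tl2CO3, THF/H2O, 0.001 M) forms C9–C10 and gives 36, where the route is rejoined.

## Further compounds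

F1 | step 14 | (4S,6R,8S)-2-(chloromethyl)-6,8-bis(triethylsilyloxy)undeca-1,10-dien-4-ol | C=CC[C@H](O[Si](CC)(CC)CC)C[C@H](O[Si](CC)(CC)CC)C[C@@H](O)CC(=C)CCl
F2 | step 14 | (4S,6S,8S)-2-(chloromethyl)-4,6,8-tris(triethylsilyloxy)undeca-1,10-diene | C=CC[C@H](O[Si](CC)(CC)CC)C[C@H](O[Si](CC)(CC)CC)C[C@@H](O[Si](CC)(CC)CC)CC(=C)CCl
F3 | step 16 | (4R,6R,8S)-4-hydroxy-6,8-bis(triethylsilyloxy)undec-10-en-2-one | C=CC[C@H](O[Si](CC)(CC)CC)C[C@H](O[Si](CC)(CC)CC)C[C@@H](O)CC(C)=O
F4 | step 16 | (4R,6S,8S)-4,6,8-tris(triethylsilyloxy)undec-10-en-2-one | C=CC[C@H](O[Si](CC)(CC)CC)C[C@H](O[Si](CC)(CC)CC)C[C@@H](O[Si](CC)(CC)CC)CC(C)=O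
F5 | step 16 | (3R,13S,15S,19R,21S,23S)-15-hydroxy-2-methyl-11,17-dioxo-13,19,21,23-tetrakis(triethylsilyloxy)hexacos-25-en-3-yl 2-(diethoxyphosphoryl)propanoate | C=CC[C@H](O[Si](CC)(CC)CC)C[C@H](O[Si](CC)(CC)CC)C[C@@H](O[Si](CC)(CC)CC)CC(=O)C[C@@H](O)C[C@H](O[Si](CC)(CC)CC)CC(=O)CCCCCCC[C@H](C(C)C)OC(=O)C(C)P(=O)(OCC)OCC
F6 | step 16 | (3R,13S,15S,19R,21S,23S)-2-methyl-11,17-dioxo-13,15,19,21,23-pentakis(triethylsilyloxy)hexacos-25-en-3-yl 2-(diethoxyphosphoryl)propanoate | C=CC[C@H](O[Si](CC)(CC)CC)C[C@H](O[Si](CC)(CC)CC)C[C@@H](O[Si](CC)(CC)CC)CC(=O)C[C@@H](O[Si](CC)(CC)CC)C[C@H](O[Si](CC)(CC)CC)CC(=O)CCCCCCC[C@H](C(C)C)OC(=O)C(C)P(=O)(OCC)OCC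
F7 | step 24 | (3R,13S,15S,19R,21S,23S,25S,27E)-25-hydroxy-2-methyl-11,17-dioxo-28-(4,4,5,5-tetramethyl-1,3,2-dioxaborolan-2-yl)-13,15,19,21,23-pentakis(triethylsilyloxy)octacos-27-en-3-yl (2E,4E,6E,8E)-9-bromo-2-methylnona-2,4,6,8-tetraenoate | CC1(C)OB(/C=C/C[C@H](O)C[C@H](O[Si](CC)(CC)CC)C[C@H](O[Si](CC)(CC)CC)C[C@@H](O[Si](CC)(CC)CC)CC(=O)C[C@@H](O[Si](CC)(CC)CC)C[C@H](O[Si](CC)(CC)CC)CC(=O)CCCCCCC[C@H](C(C)C)OC(=O)/C(C)=C/C=C/C=C/C=C/Br)OC1(C)C
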